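**Retrosynthetic overview**

1. The target is one 2H-pyran-2-one ring (O1, C2–C6) with methoxy groups at C3 and C4, a methyl at C5 and a 10-(methylsulfanyl)decyl chain at C6. The C–S bond, the C5–CH3 bond and the O4–CH3 bond are cut last (thiolate substitution of a chloride, iodination then Suzuki methylation, O-methylation).
2. The strategy rests on reading the ring as two halves: O1–C6=C5 is an enol ester that an alkyne can deliver, and C2(=O)–C3(OMe)–C4(–O) is a 2-methoxy-3-oxo ester. The ring is therefore a tert-butyl 2-methoxy-3-oxo-4-ynoate closed by forming O1–C6 under gold π-acid catalysis.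
3. The ynone keto ester comes from aldol addition of the enolate of tert-butyl 2-methoxyacetate to 13-chlorotridec-2-ynal, then oxidation. The ynal comes from 1-bromo-10-chlorodecane by acetylide alkylation and formylation.
4. Only one ring is formed (the pyranone, in step 6). Sulfur is introduced last because it would bind gold and be attacked by the iodinating agent.

Key step: step 6

Remark: compounds 9 and 10 are carried as stereoisomeric mixtures (racemic; 9 as a diastereomer mixture), because both centres become sp2 in the ring and the target has no stereocentre.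

**Route**

Step 1
Reactants: 1 1-bromo-10-chlorodecane
Product: 2 12-chlorododec-1-yne
Conditions: LiC≡CH·H2NCH2CH2NH2 (1.2 equiv), DMSO, 10 °C to rt
Reagents that add atoms: lithium acetylide ethylenediamine complex, [Li+].[C-]#C.NCCN
Why: SN2 alkylation of an acetylide, in which bromide is displaced much faster than chloride in DMSO, so the terminal chloride should be kept for the end of the route.

Step 2
Reactants: 2 12-chlorododec-1-yne
Product: 5 13-chlorotridec-2-ynal, via lithium 12-chlorododec-1-yn-1-ide 3 (not isolated), via lithium 13-chloro-1-(dimethylamino)tridec-2-yn-1-olate 4 (not isolated)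
Conditions: n-BuLi, THF, −78 °C; DMF, −78 to 0 °C; inverse quench into aq. KH2PO4/MTBE, 0 °C
Reagents that add atoms: N,N-dimethylformamide, CN(C)C=O
Why: Formylation of a lithium alkynide with DMF, in which deprotonation of the terminal alkyne outruns any attack on the primary chloride at −78 °C and the tetrahedral adduct 4 releases the ynal only on the buffered quench, which keeps dimethylamine from adding to the product.

Step 3
Reactants: 6 methoxyacetic acid
Product: 7 tert-butyl 2-methoxyacetate
Conditions: t-BuOC(=NH)CCl3, BF3·OEt2 (cat.), CH2Cl2/cyclohexane, rt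
Reagents that add atoms: tert-butyl 2,2,2-trichloroacetimidate, CC(C)(C)OC(=N)C(Cl)(Cl)Cl
Why: Acid-catalysed tert-butylation of a carboxylic acid by a trichloroacetimidate, driven by formation of the neutral trichloroacetamide and free of strong acid or base.

Step 4
Reactants: 7 tert-butyl 2-methoxyacetate; 5 13-chlorotridec-2-ynal
Product: 9 tert-butyl 15-chloro-3-hydroxy-2-methoxypentadec-4-ynoate (mixture of diastereomers, each racemic), via lithium 1-tert-butoxy-2-methoxyethen-1-olate 8 (not isolated)
Conditions: LiN(i-Pr)2 (from i-Pr2NH and n-BuLi), THF, −78 °C; then 5, −78 °C; AcOH quench at −78 °C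
Reagents that add atoms: none
Why: Aldol addition of a lithium ester enolate to an ynal, which should be 1,2-selective at −78 °C; the two new centres (C2, C3) need no control because C3 is oxidised in step 5 and C2 becomes sp2 in step 6.

Step 5
Reactants: 9 tert-butyl 15-chloro-3-hydroxy-2-methoxypentadec-4-ynoate
Product: 10 tert-butyl 15-chloro-2-methoxy-3-oxopentadec-4-ynoate (racemic at C2, in equilibrium with its enol)
Conditions: MnO2 (activated, excess), CH2Cl2, rt; filtration, used crude
Reagents that add atoms: none
Why: MnO2 oxidation of a propargylic alcohol to the ynone, a neutral heterogeneous method that should spare the base- and acid-sensitive 2-methoxy-3-oxo ester and needs only filtration.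

Step 6
Reactants: 10 tert-butyl 15-chloro-2-methoxy-3-oxopentadec-4-ynoate
Product: 11 6-(10-chlorodecyl)-4-hydroxy-3-methoxy-2H-pyran-2-one
Conditions: Ph3PAuNTf2 (5 mol %), MeNO2/AcOH 4:1, rt
Reagents that add atoms: none
Why: The cationic monovalent gold centre of Ph3PAuNTf2 binds the C4≡C5 triple bond of 10, and because the C3 ketone polarises the ynone, its β-carbon (C5, the future ring C6) is the electrophilic end; the carbonyl oxygen of the tert-butyl ester attacks it anti to gold to give a vinyl-gold 2-tert-butoxy oxocarbenium ion. This ion sheds its tert-butyl group as isobutene, protodeauration at the future C5 (helped by AcOH) frees the catalyst, and enolisation of the pyran-2,4-dione gives the aromatic 4-hydroxy-2-pyrone 11. The closest known reaction type is the gold-catalysed cycloisomerisation of tert-butyl 3-oxo-4-ynoates to 4-hydroxy-2-pyrones, applied here to a 2-methoxy-substituted member. The one ring is closed in the 6-endo-dig mode by forming O1–C6, and no stereocentre is created, since C2 of 10 becomes the sp2 carbon C3. The step needs 6-endo over 5-exo closure, which the ynone polarisation secures because attack at the α-carbon would give a strained 2-alkylidene furan-3-one. It also needs the ester oxygen to react before the keto ester degrades, which the neutral conditions and the irreversible loss of isobutene secure.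

Step 7
Reactants: 11 6-(10-chlorodecyl)-4-hydroxy-3-methoxy-2H-pyran-2-one
Product: 12 6-(10-chlorodecyl)-3,4-dimethoxy-2H-pyran-2-one
Conditions: Me2SO4, K2CO3, acetone, reflux
Reagents that add atoms: dimethyl sulfate, COS(=O)(=O)OC
Why: O-Alkylation of the potassium pyronate (a vinylogous carboxylate) with dimethyl sulfate, conditions that favour the 4-methoxy-2-pyrone over the 2-methoxy-4-pyrone isomer, with C-methylation excluded because C3 is already substituted.

Step 8
Reactants: 12 6-(10-chlorodecyl)-3,4-dimethoxy-2H-pyran-2-one
Product: 13 6-(10-chlorodecyl)-5-iodo-3,4-dimethoxy-2H-pyran-2-one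
Conditions: NIS, CF3CO2H (cat.), MeCN, rt
Reagents that add atoms: N-iodosuccinimide, O=C1CCC(=O)N1I
Why: Electrophilic halogenation of a 2-pyrone at C5, the only ring carbon still bearing hydrogen and the β-carbon of the O1–C6=C5 enol ester unit, with acid-activated NIS as the iodonium source.

Step 9
Reactants: 13 6-(10-chlorodecyl)-5-iodo-3,4-dimethoxy-2H-pyran-2-one
Product: 14 6-(10-chlorodecyl)-3,4-dimethoxy-5-methyl-2H-pyran-2-one
Conditions: trimethylboroxine, Pd(dppf)Cl2 (5 mol %), K2CO3, 1,4-dioxane, 95 °C
Reagents that add atoms: trimethylboroxine, CB1OB(C)OB(C)O1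
Why: Suzuki–Miyaura methylation, in which the C5–I bond adds oxidatively to zerovalent palladium, the base-activated boroxine transfers methyl and reductive elimination forms C5–CH3, while the primary alkyl chloride is inert to this catalyst.

Step 10
Reactants: 14 6-(10-chlorodecyl)-3,4-dimethoxy-5-methyl-2H-pyran-2-one
Product: 15 3,4-dimethoxy-5-methyl-6-[10-(methylsulfanyl)decyl]-2H-pyran-2-one (target)
Conditions: NaSMe (1.1 equiv), DMF, 0 °C to rt
Reagents that add atoms: sodium methanethiolate, C[S-].[Na+]
Why: SN2 displacement of a primary chloride by thiolate in a dipolar aprotic solvent, which should be faster at or below room temperature than attack on the fully substituted, donor-rich pyranone ring when the thiolate is kept near one equivalent.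

**Compound list**

1 | 1-bromo-10-chlorodecane | ClCCCCCCCCCCBr | starting material
2 | 12-chlorododec-1-yne | C#CCCCCCCCCCCCl | intermediate
3 | lithium 12-chlorododec-1-yn-1-ide | [Li+].[C-]#CCCCCCCCCCCCl | intermediate
4 | lithium 13-chloro-1-(dimethylamino)tridec-2-yn-1-olate | [Li+].[O-]C(N(C)C)C#CCCCCCCCCCCCl | intermediate
5 | 13-chlorotridec-2-ynal | O=CC#CCCCCCCCCCCCl | intermediate
6 | methoxyacetic acid | COCC(=O)O | starting material
7 | tert-butyl 2-methoxyacetate | COCC(=O)OC(C)(C)C | intermediate
8 | lithium 1-tert-butoxy-2-methoxyethen-1-olate | [Li+].[O-]C(=COC)OC(C)(C)C | intermediate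
9 | tert-butyl 15-chloro-3-hydroxy-2-methoxypentadec-4-ynoate (diastereomer mixture, racemic) | COC(C(=O)OC(C)(C)C)C(O)C#CCCCCCCCCCCCl | intermediate
10 | tert-butyl 15-chloro-2-methoxy-3-oxopentadec-4-ynoate (racemic) | COC(C(=O)OC(C)(C)C)C(=O)C#CCCCCCCCCCCCl | intermediate
11 | 6-(10-chlorodecyl)-4-hydroxy-3-methoxy-2H-pyran-2-one | COc1c(O)cc(CCCCCCCCCCCl)oc1=O | intermediate
12 | 6-(10-chlorodecyl)-3,4-dimethoxy-2H-pyran-2-one | COc1cc(CCCCCCCCCCCl)oc(=O)c1OC | intermediate
13 | 6-(10-chlorodecyl)-5-iodo-3,4-dimethoxy-2H-pyran-2-one | COc1c(I)c(CCCCCCCCCCCl)oc(=O)c1OC | intermediate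
14 | 6-(10-chlorodecyl)-3,4-dimethoxy-5-methyl-2H-pyran-2-one | COc1c(C)c(CCCCCCCCCCCl)oc(=O)c1OC | intermediate
15 | 3,4-dimethoxy-5-methyl-6-[10-(methylsulfanyl)decyl]-2H-pyran-2-one | COc1c(C)c(CCCCCCCCCCSC)oc(=O)c1OC | target

**Step count**

Total steps: 10. Longest linear sequence: 9 steps (steps 1, 2, 4, 5, 6, 7, 8, 9, 10 from 1-bromo-10-chlorodecane); step 3 is a one-step side branch.

**Steps most likely to fail**

Step 6. The cyclisation may stall through chelation of gold by the enolised 2-methoxy-3-oxo ester, or the labile keto ester may degrade or close in the 5-exo sense before the 6-endo pathway takes over. The fallback sets out from 10. Conjugate addition of diethylamine to the ynone (Et2NH, EtOH, 0 °C to rt) should give tert-butyl 15-chloro-5-(diethylamino)-2-methoxy-3-oxopentadec-4-enoate F1 (alkene geometry immaterial), a vinylogous amide that is a masked 3,5-dioxo ester. CF3CO2H in CH2Cl2 then cleaves the tert-butyl ester to 15-chloro-5-(diethylamino)-2-methoxy-3-oxopentadec-4-enoic acid F2, which is not isolated. Its carboxyl oxygen adds to the protonated enaminone carbon C5 and expels diethylamine, the classical addition–elimination lactonisation of 3,5-dioxo acid derivatives, and the route is rejoined at 11.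

Step 8. C5 of the O-methylated pyranone may be too weakly nucleophilic for clean iodination, and forcing with stronger acid could cause demethylation of the C4 ether. The fallback sets out from 11 and halogenates before O-methylation, when the ring is a much more electron-rich pyronate. NIS in MeCN (or I2 with K2CO3 in aqueous THF) should give 6-(10-chlorodecyl)-4-hydroxy-5-iodo-3-methoxy-2H-pyran-2-one F3. O-Methylation as in step 7 (Me2SO4, K2CO3, acetone) then rejoins the route at 13.

Step 10. Thiolate may attack the ring in competition with chloride displacement, by SN2 demethylation of the C4 methyl ether or by addition–elimination at C4. The fallback sets out from 14. Finkelstein exchange (NaI, acetone, reflux) should give 6-(10-iododecyl)-3,4-dimethoxy-5-methyl-2H-pyran-2-one F4. This iodide is then treated with exactly one equivalent of NaSMe in THF/MeOH at −20 °C, where substitution at the primary iodide should be far faster than any ring reaction, and the route is rejoined at 15.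

**Further compounds**

F1 | step 6 | tert-butyl 15-chloro-5-(diethylamino)-2-methoxy-3-oxopentadec-4-enoate | CCN(CC)C(CCCCCCCCCCCl)=CC(=O)C(OC)C(=O)OC(C)(C)C
F2 | step 6 | 15-chloro-5-(diethylamino)-2-methoxy-3-oxopentadec-4-enoic acid | CCN(CC)C(CCCCCCCCCCCl)=CC(=O)C(OC)C(=O)O
F3 | step 8 | 6-(10-chlorodecyl)-4-hydroxy-5-iodo-3-methoxy-2H-pyran-2-one | COc1c(O)c(I)c(CCCCCCCCCCCl)oc1=O
F4 | step 10 | 6-(10-iododecyl)-3,4-dimethoxy-5-methyl-2H-pyran-2-one | COc1c(C)c(CCCCCCCCCCI)oc(=O)c1OC
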